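**Conventions.** Labdane numbering is used throughout: decalin C1–C10, side chain C11–C12, butenolide C13–C16, C17 on C8, C18 (CH3) and C19 (CH2OAc) on C4, C20 on C10. β is the face of C20. Read this way, the target SMILES is (2R,4S,5S,6S,10S): 10β-CH3, 5β-H, 19β (CH2OAc), 18α, 2α-OH, 6α-OH.

Assumption: in step 5 the attacked face of 7 is taken from the usual binding model for enones on protonated oxazaborolidines (O4 bound through the lone pair syn to C3–H, C3–H···O contact, one C=C face covered by the geminal phenyl); on this model the (3aR) catalyst leads to 8, and its antipode is equally accessible.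

## The problem

1. The skeleton is a labdane, but H5 and C20 are on the same face, so the decalin is cis-fused. The cationic polyene cyclisations and the trans-selective annulation/reductive alkylation chemistry of normal labdanes therefore do not apply.
2. C5 sits between two quaternary carbons (C4 and C10) and next to the C6 carbinol. C19 must be syn to C20, which puts them 1,3-diaxial on ring A in the preferred conformer.
3. Ring B holds a tetrasubstituted C8=C9 alkene that abuts C10 and carries the C11–C16 chain. The C2 carbinol is remote from every other stereocenter.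
4. Once C5 and C10 are set cis, the fold of the bicycle can control C6 (hydride on the convex face) and C2 (the 2α-alcohol is equatorial and thermodynamically preferred, whereas a hydride reagent is kept off the β face by axial C19 and C20). C4 cannot be relayed in this way and has to be set together with C5 and C10.
5. The butenolide does not survive strong base, hydride or electron-transfer reagents. The single acetate stands beside two free secondary hydroxyls, so it has to be placed while those are absent or inert. The homoallylic 6-OH and the tetrasubstituted alkene are acid-sensitive.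
6. The feature that makes the key step possible is ring B. C5–C10 carry methyl groups on C8 and C10, oxygen on C6 and a carbon substituent on C9, which is the substitution pattern of 2,6-dimethyl-1,4-benzoquinone (C6 and C9 are the two carbonyls). The cis H5/C20 fusion is the stereochemical signature of a [4+2] adduct across a quinone C=C. Ring A (C1–C4, oxygen on C2) is the trace of a 2-silyloxy-1,3-diene whose substituted terminus is C4.

## Retrosynthesis

**Side chain last.** The C12–C13 bond of 19 is cut to give the 9-vinyl diene 16 and commercial 4-bromofuran-2(5H)-one 17. Forward, hydroboration of the C11=C12 vinyl group (trialkylborane 18) is followed by a B-alkyl Suzuki–Miyaura coupling. Cutting C9–C11 instead would need a non-commercial butenolide-ethyl metal. The chosen cut brings in the most sensitive group after all reductions. The forward reaction must hydroborate only the monosubstituted alkene and tolerate two hydroxyls and an acetate.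

**C2 carbinol and acetate.** 16 comes from ketone 15 by electron-transfer reduction, and 15 from keto diol 14 by acetylation. Placing the acetate while C2 is still a ketone avoids any competition between the primary C19 hydroxyl and the unhindered equatorial 2-OH; the only other hydroxyl (6α, axial, beside C5) is inert. The reduction must be thermodynamic in outcome and spare acetate and diene.

**C9–C11 bond.** 14 comes from the fully silylated diene 13 by global desilylation, and 13 from enol triflate 12 by Stille vinylation. 12 is made from enone 10 by conjugate reduction and O-triflation of the enolate 11. This fixes the tetrasubstituted C8=C9 alkene regiospecifically. Carbonyl addition to the C9 ketone followed by dehydration would fight the two flanking substituted carbons and give no regiocontrol.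

**C6 carbinol.** 10 is the triethylsilyl ether of alcohol 9, which comes from ene-dione 8 by 1,2-reduction. Of the two quinone-derived carbonyls only C6 is accessible, and the convex face of the cis-bicycle is the face of H5. The reduction must be chemo- and face-selective.

**Key disconnection.** Cutting C1–C10 and C4–C5 of 8 gives diene 6 and 2,6-dimethyl-1,4-benzoquinone 7. This one cut removes ring A, both quaternary carbons, the cis fusion and three contiguous stereocenters. It leaves an achiral acyclic diene and a commercial achiral quinone that already holds every ring-B carbon in the right oxidation pattern. Neighbouring cuts (C4–C5 alone by enolate coupling, or C5–C10/C6–C7 by intramolecular cycloaddition) require stereocenters to be made beforehand. The forward reaction must be regio-, endo- and face-selective and must transfer the diene geometry to C4.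

**Diene.** 6 comes from Z-enone 4 through its kinetic dienolate 5. 4 comes from N-methoxy-N-methylamide 3, this from hydroxy amide 2, and 2 from 4-methylfuran-2(5H)-one 1 by ring opening. The lactone ring of 1 holds carbonyl and CH2O cis, so the Z geometry that will become the C4 configuration is bought, not made.

## Roads not taken

Alternative 1: The most obvious plan is a Robinson annulation to the angular-methyl octalindione A1, with the saturated ketone as C9 and the enone as ring A, followed by alkylation at C4 and side-chain attachment at C9. The forward key step would be the amine-catalysed annulation. It places the enone oxygen on C3, not C2, and gives no oxygen on C6 and no methyl on C8. Metal–ammonia reductive alkylation would give the trans fusion, so the cis fusion and the C4 centre would each need a separate, unrelayed operation. The chosen cycloaddition delivers the C6 and C9 oxygens, both methyls, the cis fusion and C4 in one event.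

Alternative 2: An intramolecular Diels–Alder reaction of triene A2 would close both rings by forming C5–C10 and C6–C7. The diene is C7=C8–C9=C10 with the C1–C4 tether cis on C10, and the dienophile is a (Z)-C5=C6 alkenylboronate that is oxidised later to 6-OH. The diene is tetrasubstituted with a fully substituted terminus and reaches the s-cis conformer only with difficulty, and the dienophile is not activated. C2 and the quaternary C4 would have to be made first in an open chain, so the run-up is long and two stereocenters have to be made separately where the chosen plan needs one catalytic event.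

Alternative 3: The same quinone cycloaddition could be run with the symmetrical 4,4-dimethyl diene A3 to give the gem-dimethyl cycloadduct A4. C19 would then be hydroxylated late, by 1,5-hydrogen transfer to a C6 alkoxy radical or by a cytochrome P450 monooxygenase. This removes the geometry question of the diene. But both hydroxyls of the target lie on the α face, so any oxygen-directed abstraction addresses C18, the wrong methyl, and an enzyme would have to tell apart two methyls on a carbon with no nearby handle. Epimeric alcohols and later inversions would be needed. In the chosen plan the C19 oxygen is part of the diene and the ring of 1 decides which C4 substituent carries it.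

Key step: step 5

## Route

Step 1
Reactants: 1 4-methylfuran-2(5H)-one
Product: 2 (2Z)-4-hydroxy-N-methoxy-N,3-dimethylbut-2-enamide
Conditions: MeNH(OMe)·HCl, AlMe3, CH2Cl2, 0 °C → rt; crude product used at once
Reagents that add atoms: N,O-dimethylhydroxylamine hydrochloride, CNOC.Cl
Why: Aminolysis of a lactone by an aluminium amide; the ring of 1 holds C=O and CH2O cis, so the opened amide is Z by construction, and the β,β-disubstituted alkene resists conjugate addition.

Step 2
Reactants: 2 (2Z)-4-hydroxy-N-methoxy-N,3-dimethylbut-2-enamide
Product: 3 (2Z)-4-{[tert-butyl(dimethyl)silyl]oxy}-N-methoxy-N,3-dimethylbut-2-enamide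
Conditions: TBSCl, imidazole, DMF, 0 °C → rt
Reagents that add atoms: tert-butyl(chloro)dimethylsilane, CC(C)(C)[Si](C)(C)Cl
Why: Standard silylation of a primary alcohol; it blocks relactonisation of the Z-hydroxy amide.

Step 3
Reactants: 3 (2Z)-4-{[tert-butyl(dimethyl)silyl]oxy}-N-methoxy-N,3-dimethylbut-2-enamide
Product: 4 (3Z)-5-{[tert-butyl(dimethyl)silyl]oxy}-4-methylpent-3-en-2-one
Conditions: MeMgBr, THF, −78 → 0 °C; cold aq NH4Cl
Reagents that add atoms: methylmagnesium bromide, C[Mg]Br
Why: Ketone synthesis from an N-methoxy-N-methylamide through the stable magnesium chelate, which prevents over-addition; the cold, near-neutral quench should keep the Z geometry.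

Step 4
Reactants: 4 (3Z)-5-{[tert-butyl(dimethyl)silyl]oxy}-4-methylpent-3-en-2-one
Product: 6 tert-butyl(dimethyl){[(2Z)-2-methyl-4-{[tri(propan-2-yl)silyl]oxy}penta-2,4-dien-1-yl]oxy}silane (Z-diene), via lithium dienolate 5 (not isolated)
Conditions: LiN(i-Pr)2, THF, −78 °C; then TIPSOTf, −78 → 0 °C
Reagents that add atoms: tri(propan-2-yl)silyl trifluoromethanesulfonate, CC(C)[Si](OS(=O)(=O)C(F)(F)F)(C(C)C)C(C)C
Why: Kinetic deprotonation of the enone at the acetyl methyl gives the cross-conjugated enolate, which is O-silylated; the trisubstituted alkene is not touched, so the Z geometry is carried into the diene.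

Step 5
Reactants: 6 Z-diene; 7 2,6-dimethyl-1,4-benzoquinone
Product: 8 (4aR,5S,8aS)-5-({[tert-butyl(dimethyl)silyl]oxy}methyl)-2,5,8a-trimethyl-7-{[tri(propan-2-yl)silyl]oxy}-4a,5,8,8a-tetrahydronaphthalene-1,4-dione (cis-fused cycloadduct: C6 and C9 carbonyls, C7=C8, C2 silyl enol ether, 19-OTBS)
Conditions: (3aR)-1-(2-methylphenyl)-3,3-diphenyltetrahydro-1H,3H-pyrrolo[1,2-c][1,3,2]oxazaborole (20 mol %), HN(SO2CF3)2 (20 mol %), CH2Cl2/toluene, −78 → −40 °C
Reagents that add atoms: none
Why: Diels–Alder reaction: the protonated oxazaborolidine binds O4 of 7 (the carbonyl flanked by two C–H; the other is buried between two methyls) and lowers the LUMO of the adjacent C=C, and the 2-silyloxydiene adds in a concerted but asynchronous endo [4+2] in which its nucleophilic CH2 terminus (C1) bonds to the methyl-bearing β-carbon (future C10) and its disubstituted terminus (C4) to the α-CH (future C5), so the two fully substituted carbons are never joined to each other. The closest known reaction types are the oxazaborolidinium-catalysed enantioselective Diels–Alder reaction of 2-silyloxybutadienes with methyl-substituted 1,4-benzoquinones and the Lewis acid-promoted cycloaddition of 4,4-disubstituted 2-silyloxydienes with hindered cyclic enones. Ring A is closed by the [4+2] itself (bonds C1–C10 and C4–C5, six-membered, suprafacial on both partners). For C5 and C10 the cis fusion follows from suprafacial addition to the quinone C=C and the absolute configuration from the catalyst, which covers one face of the bound C=C with a phenyl group; the two C=C bonds of 7 are equivalent by symmetry, so only a face has to be chosen. For C4 the Z geometry of 6 (CH2OTBS as the inside substituent) and the endo transition state place C19 on the face of H5 and C20 and the methyl C18 on the face of ring B. The step needs regio-, endo- and face selectivity and faithful transfer of the Z geometry: the first is secured by the matched polarisation of the partners, the second by the preference of the quinone ring to lie under the diene (the exo mode would push the angular methyl into the diene), the third by the catalyst and the fourth by a concerted course at low temperature.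

Step 6
Reactants: 8 cis-fused cycloadduct
Product: 9 6α-hydroxy enone (8 with the C6 carbonyl reduced to the 6α-hydroxyl, 6S; C9 ketone, C7=C8, 2-OTIPS enol ether and 19-OTBS unchanged)
Conditions: NaBH4, CeCl3·7H2O, MeOH/CH2Cl2, −78 °C
Reagents that add atoms: none
Why: Luche 1,2-reduction; the C9 carbonyl is shut between quaternary C10 and methyl-bearing C8, so only C6 reacts, and hydride arrives on the convex β face beside H5 because ring A covers the α face, giving the 6α-alcohol. The reduction also removes the risk of epimerisation at C5, which is α to the C6 carbonyl in 8.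

Step 7
Reactants: 9 6α-hydroxy enone
Product: 10 6α-triethylsilyl ether of 9
Conditions: TESOTf, 2,6-lutidine, CH2Cl2, −78 → 0 °C
Reagents that add atoms: triethylsilyl trifluoromethanesulfonate, CC[Si](CC)(CC)OS(=O)(=O)C(F)(F)F
Why: Silylation of a hindered secondary alcohol with a silyl triflate; it keeps an alkoxide out of step 8 and stops base-induced isomerisation of the γ-hydroxy enone.

Step 8
Reactants: 10 6α-triethylsilyl ether of 9
Product: 12 C9 enol triflate (9-trifluoromethylsulfonyloxy-Δ8(9), C7H2, 6α-OTES, 2-OTIPS enol ether, 19-OTBS), via lithium enolate 11 (not isolated)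
Conditions: LiBH(s-Bu)3, THF, −78 °C; then 2-[N,N-bis(trifluoromethylsulfonyl)amino]-5-chloropyridine, −78 → 0 °C
Reagents that add atoms: 2-[N,N-bis(trifluoromethylsulfonyl)amino]-5-chloropyridine, O=S(=O)(N(c1ccc(Cl)cn1)S(=O)(=O)C(F)(F)F)C(F)(F)F
Why: Conjugate reduction with enolate trapping: hydride adds to the unsubstituted β-carbon C7 (the C9 carbonyl is too hindered for 1,2-attack) and the C8=C9 enolate formed regiospecifically is O-triflated. No stereocenter is formed, and the tetrasubstituted alkene is fixed in its final position.

Step 9
Reactants: 12 C9 enol triflate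
Product: 13 9-vinyl diene (12 with OTf replaced by CH=CH2, C11=C12)
Conditions: tributyl(vinyl)stannane, Pd(PPh3)4 (10 mol %), CuCl, LiCl, DMSO, 60 °C
Reagents that add atoms: tributyl(vinyl)stannane, C=C[Sn](CCCC)(CCCC)CCCC
Why: Stille coupling under copper-accelerated conditions, which are established for hindered 2,6,6-trisubstituted cyclohexenyl triflates; it forms C9–C11 and leaves all three silyl groups in place.

Step 10
Reactants: 13 9-vinyl diene
Product: 14 keto diol (19-OH, 6α-OH, C2 ketone, C8=C9, 9-vinyl; cis-fused, 10β-CH3, 4α-CH3)
Conditions: HF·pyridine, pyridine, THF, 0 °C → rt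
Reagents that add atoms: none
Why: Buffered fluoride cleavage of all three silyl groups; the silyl enol ether gives the C2 ketone. 14 may rest in part as its 2,19-hemiketal, which stays in equilibrium with the open form.

Step 11
Reactants: 14 keto diol
Product: 15 19-acetate of 14 (C2 ketone, free 6α-OH)
Conditions: Ac2O, pyridine, DMAP (cat.), CH2Cl2, 0 °C
Reagents that add atoms: acetic anhydride, CC(=O)OC(C)=O
Why: Acylation of the only reactive hydroxyl: the 6α-OH is axial and lies beside C5 with its two quaternary neighbours, and no C2 hydroxyl exists yet, so the primary C19 alcohol is acetylated alone.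

Step 12
Reactants: 15 19-acetate of 14
Product: 16 19-acetoxy-2α,6α-diol (15 with C2=O reduced to the 2α-hydroxyl, 2R)
Conditions: SmI2, H2O, THF, 0 °C
Reagents that add atoms: none
Why: Single-electron (ketyl) reduction should give the thermodynamically preferred equatorial 2α-alcohol, as dissolving-metal reductions do for ketones flanked by two syn-axial groups, whereas hydride reagents would be kept off the β face by axial C19 and C20 and give the 2β-epimer. Acetate, diene and the free alcohol are inert to divalent samarium in the absence of amine or HMPA.

Step 13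
Reactants: 16 19-acetoxy-2α,6α-diol; 17 4-bromofuran-2(5H)-one
Product: 19 target, 19-acetoxy-2α,6α-dihydroxy-5β-H-labda-8,13-dien-15,16-olide (2R,4S,5S,6S,10S), via trialkylborane 18 (not isolated)
Conditions: 9-BBN-H (3.5 equiv), THF, rt; then 17, Pd(dppf)Cl2 (10 mol %), AsPh3, aq K3PO4, DMF, rt → 40 °C
Reagents that add atoms: none
Why: Anti-Markovnikov hydroboration of the only unhindered alkene (the tetrasubstituted C8=C9 is inert; the hydroxyls are held as borinates), then B-alkyl Suzuki–Miyaura coupling with the bromobutenolide to form C12–C13. The mild phosphate base should spare the hindered acetate and the lactone.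

## Compound list

1 | 4-methylfuran-2(5H)-one | CC1=CC(=O)OC1 | starting material
2 | (2Z)-4-hydroxy-N-methoxy-N,3-dimethylbut-2-enamide | CON(C)C(=O)/C=C(/C)CO | intermediate
3 | (2Z)-4-{[tert-butyl(dimethyl)silyl]oxy}-N-methoxy-N,3-dimethylbut-2-enamide | CON(C)C(=O)/C=C(/C)CO[Si](C)(C)C(C)(C)C | intermediate
4 | (3Z)-5-{[tert-butyl(dimethyl)silyl]oxy}-4-methylpent-3-en-2-one | CC(=O)/C=C(/C)CO[Si](C)(C)C(C)(C)C | intermediate
5 | lithium dienolate of 4 | [Li]OC(=C)/C=C(/C)CO[Si](C)(C)C(C)(C)C | intermediate
6 | tert-butyl(dimethyl){[(2Z)-2-methyl-4-{[tri(propan-2-yl)silyl]oxy}penta-2,4-dien-1-yl]oxy}silane | C=C(O[Si](C(C)C)(C(C)C)C(C)C)/C=C(/C)CO[Si](C)(C)C(C)(C)C | intermediate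
7 | 2,6-dimethyl-1,4-benzoquinone | CC1=CC(=O)C=C(C)C1=O | starting material
8 | (4aR,5S,8aS)-5-({[tert-butyl(dimethyl)silyl]oxy}methyl)-2,5,8a-trimethyl-7-{[tri(propan-2-yl)silyl]oxy}-4a,5,8,8a-tetrahydronaphthalene-1,4-dione | CC(C)(C)[Si](C)(C)OC[C@@]1(C)C=C(O[Si](C(C)C)(C(C)C)C(C)C)C[C@]2(C)C(=O)C(C)=CC(=O)[C@H]12 | intermediate
9 | 6α-hydroxy enone (8 with C6=O reduced to 6α-OH) | CC(C)(C)[Si](C)(C)OC[C@@]1(C)C=C(O[Si](C(C)C)(C(C)C)C(C)C)C[C@]2(C)C(=O)C(C)=C[C@H](O)[C@H]12 | intermediate
10 | 6α-triethylsilyl ether of 9 | CC(C)(C)[Si](C)(C)OC[C@@]1(C)C=C(O[Si](C(C)C)(C(C)C)C(C)C)C[C@]2(C)C(=O)C(C)=C[C@H](O[Si](CC)(CC)CC)[C@H]12 | intermediate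
11 | lithium C8=C9 enolate from conjugate reduction of 10 | CC(C)(C)[Si](C)(C)OC[C@@]1(C)C=C(O[Si](C(C)C)(C(C)C)C(C)C)C[C@]2(C)C(O[Li])=C(C)C[C@H](O[Si](CC)(CC)CC)[C@H]12 | intermediate
12 | C9 enol triflate (Δ8(9), 6α-OTES, 2-OTIPS enol ether, 19-OTBS) | CC(C)(C)[Si](C)(C)OC[C@@]1(C)C=C(O[Si](C(C)C)(C(C)C)C(C)C)C[C@]2(C)C(OS(=O)(=O)C(F)(F)F)=C(C)C[C@H](O[Si](CC)(CC)CC)[C@H]12 | intermediate
13 | 9-vinyl diene (tris-silylated) | CC(C)(C)[Si](C)(C)OC[C@@]1(C)C=C(O[Si](C(C)C)(C(C)C)C(C)C)C[C@]2(C)C(C=C)=C(C)C[C@H](O[Si](CC)(CC)CC)[C@H]12 | intermediate
14 | keto diol (19-OH, 6α-OH, C2 ketone, 9-vinyl) | OC[C@@]1(C)CC(=O)C[C@]2(C)C(C=C)=C(C)C[C@H](O)[C@H]12 | intermediate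
15 | 19-acetate of 14 | CC(=O)OC[C@@]1(C)CC(=O)C[C@]2(C)C(C=C)=C(C)C[C@H](O)[C@H]12 | intermediate
16 | 19-acetoxy-2α,6α-diol with 9-vinyl group | CC(=O)OC[C@@]1(C)C[C@H](O)C[C@]2(C)C(C=C)=C(C)C[C@H](O)[C@H]12 | intermediate
17 | 4-bromofuran-2(5H)-one | BrC1=CC(=O)OC1 | starting material
18 | C12 B-alkyl-9-borabicyclo[3.3.1]nonane of 16 (hydroxyls as O-borinates) | CC(=O)OC[C@@]1(C)C[C@H](OB3C4CCCC3CCC4)C[C@]2(C)C(CCB5C6CCCC5CCC6)=C(C)C[C@H](OB7C8CCCC7CCC8)[C@H]12 | intermediate
19 | 19-acetoxy-2α,6α-dihydroxy-5β-H-labda-8,13-dien-15,16-olide (2R,4S,5S,6S,10S) | CC(=O)OC[C@@]1(C)C[C@H](O)C[C@]2(C)C(CCC3=CC(=O)OC3)=C(C)C[C@H](O)[C@H]12 | target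

## Step count and risks

Total steps: 13. Longest linear sequence: 13 steps (1 → 19); 7 and 17 are bought.

**Step 5 (key step).** The inside CH2OTBS group may slow the cycloaddition within the chiral ion pair, so that desilylation of the diene competes. A stepwise Mukaiyama–Michael course would lose both the transfer of the Z geometry to C4 and the facial control. Fallback, setting out from 6 and 7: run the cycloaddition without catalyst under high pressure (about 12 kbar, CH2Cl2, rt), where a concerted endo pathway transfers the diene geometry, to give racemic 8. Then separate 8 from its antipode, ent-cycloadduct F1, by preparative chromatography on a chiral stationary phase. The route is rejoined at 8.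

**Step 6.** Facial selectivity at C6 may be poor on the flat ene-dione if the β-CH2OTBS group on C4 hinders the convex face, and C5 may epimerise if the reduction is slow. Fallback, setting out from 8: conjugate reduction of the ene-dione with KBH(s-Bu)3 (hydride to C7) and trapping with the same triflimide gives keto triflate F2. Reduction of its C6 ketone with LiBH(s-Bu)3 then occurs on a defined half-chair, where axial C1 blocks the α face and equatorial attack gives the axial 6α-alcohol, hydroxy triflate F3. Silylation with TESOTf returns to the route at 12.

**Step 8.** Hydride delivery to C7 may be slowed by the neighbouring axial 6-OTES group, and O-triflation of the very hindered enolate may be incomplete, leaving the saturated ketone. Fallback, setting out from 10: conjugate reduction with the small copper hydride [(Ph3P)CuH]6 gives saturated ketone F4 (mixture at C8). Deprotonation at C8, the only enolisable position, with KN(SiMe3)2 and O-triflation with the same triflimide returns to the route at 12.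

**Step 12.** Protonation of the ketyl-derived carbanion may not be fully selective, and over-reduction may cleave the acetate or attack the diene. Fallback, setting out from 14: hydroxyl-directed reduction with Me4NBH(OAc)3 (MeCN/AcOH, −20 °C), in which the axial C19 alkoxyborohydride delivers hydride to the β face of C2, gives triol F5. Candida antarctica lipase B with vinyl acetate then acetylates the primary hydroxyl only and returns to the route at 16.

**Step 13.** The aqueous base may cause protodeboronation, acetate loss or opening of the butenolide before transmetalation is complete. Fallback, setting out from 16: hydroboration with 9-BBN-H and oxidation with NaBO3 gives primary alcohol F6. Iodination with I2, PPh3 and imidazole gives iodide F7. A base-free reductive cross-electrophile coupling of F7 with 17 (NiBr2(dme), 4,4′-di-tert-butyl-2,2′-bipyridine, Zn, DMA) then gives 19.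

## Further compounds

F1 | step 5 | (4aS,5R,8aR)-enantiomer of 8 | CC(C)(C)[Si](C)(C)OC[C@]1(C)C=C(O[Si](C(C)C)(C(C)C)C(C)C)C[C@@]2(C)C(=O)C(C)=CC(=O)[C@@H]12
F2 | step 6 | keto triflate (C9 enol triflate, C6 ketone, C7H2) | CC(C)(C)[Si](C)(C)OC[C@@]1(C)C=C(O[Si](C(C)C)(C(C)C)C(C)C)C[C@]2(C)C(OS(=O)(=O)C(F)(F)F)=C(C)CC(=O)[C@H]12
F3 | step 6 | hydroxy triflate (C9 enol triflate, 6α-OH) | CC(C)(C)[Si](C)(C)OC[C@@]1(C)C=C(O[Si](C(C)C)(C(C)C)C(C)C)C[C@]2(C)C(OS(=O)(=O)C(F)(F)F)=C(C)C[C@H](O)[C@H]12
F4 | step 8 | saturated C9 ketone (7,8-dihydro-10, C8 undefined) | CC(C)(C)[Si](C)(C)OC[C@@]1(C)C=C(O[Si](C(C)C)(C(C)C)C(C)C)C[C@]2(C)C(=O)C(C)C[C@H](O[Si](CC)(CC)CC)[C@H]12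
F5 | step 12 | 2α,6α,19-triol with 9-vinyl group | OC[C@@]1(C)C[C@H](O)C[C@]2(C)C(C=C)=C(C)C[C@H](O)[C@H]12
F6 | step 13 | C12 primary alcohol (19-acetoxy-2α,6α,12-triol) | CC(=O)OC[C@@]1(C)C[C@H](O)C[C@]2(C)C(CCO)=C(C)C[C@H](O)[C@H]12
F7 | step 13 | C12 iodide | CC(=O)OC[C@@]1(C)C[C@H](O)C[C@]2(C)C(CCI)=C(C)C[C@H](O)[C@H]12
A1 | alternative 1 | (S)-8a-methyl-3,4,8,8a-tetrahydronaphthalene-1,6(2H,7H)-dione | C[C@]12CCC(=O)C=C1CCCC2=O
A2 | alternative 2 | triene for the intramolecular cycloaddition (tether cis on C10, (Z)-alkenylboronate, silyloxyethyl placeholder on C9) | CC(C)(C)[Si](C)(C)OC[C@@](/C=C\B1OC(C)(C)C(C)(C)O1)(C)C[C@H](O[Si](C)(C)C(C)(C)C)C/C(C)=C(/CCO[Si](C)(C)C(C)(C)C)C(C)=C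
A3 | alternative 3 | 4-methyl-2-{[tri(propan-2-yl)silyl]oxy}penta-1,3-diene | C=C(O[Si](C(C)C)(C(C)C)C(C)C)C=C(C)C
A4 | alternative 3 | gem-dimethyl cycloadduct of A3 and 7 | CC1(C)C=C(O[Si](C(C)C)(C(C)C)C(C)C)C[C@]2(C)C(=O)C(C)=CC(=O)[C@H]12
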